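**Retrosynthetic overview** (C1′–C14′ = side chain counted from the quinone; C1″–C5″ = cyclopentane, C1″ carries the chain and C3″ the 6-methylheptan-2-yl group)
1. C3–C1′: last step, Ag(I)/peroxodisulfate decarboxylative alkylation of bought menadione 25 with the C31 acid 24; the naphthoquinone ring is never built.
2. C5′–C6′: Cu-catalysed coupling of bromide 19 with (R)-citronellyl Grignard 21, whose isopropylidene is the masked CO2H.
3. Cyclopentane, the only ring formed (step 6): C1″–C2″ by aldol condensation of 1,4-keto aldehyde 13 to enone 15, then cis-selective hydrogenation and removal of C=O.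
4. Key step: C3″–C4″ by organo-SOMO α-enolation. The enamine radical cation of (R)-3,7-dimethyloctanal 2 (an α-carbonyl electrophile) is joined to enolsilane 12, two α-carbons that are both normally nucleophilic; this sets C3″.
5. 12 comes from (S)-citronellyl bromide 3, (R)-3-bromo-2-methylpropanol 4 and methyl vinyl ketone 8 (Cu coupling C8′–C9′, cross-metathesis).

Assumption: descriptors are read from the given SMILES (3′S,7′S,11′R; cyclopentane 1R,3S = cis; side chain 2R); both citronellyl bromide antipodes, (R)-citronellal, 4, LiTMP and the imidazolidinone catalyst are bought. The catalyst antipode in step 5 is chosen from MacMillan's facial model, not from a recalled literature example.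

**Step 1**
Reactants: 1 (R)-citronellal
Product: 2 (3R)-3,7-dimethyloctanal
Conditions: H2 (1 atm), 5% Pd/C, EtOAc, rt
Reagents that add atoms: none
Why: Chemoselective heterogeneous hydrogenation reduces the trisubstituted C=C much faster than the aldehyde, leaves C3 untouched, and removes the alkene that would otherwise trap the radical cation in step 5.

**Step 2**
Reactants: 3 (S)-citronellyl bromide; 4 (2R)-3-bromo-2-methylpropan-1-ol
Product: 7 (2S,6R)-2,6,10-trimethylundec-9-en-1-ol, via (S)-citronellylmagnesium bromide 5 (not isolated), via chloromagnesium alkoxide 6 (not isolated)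
Conditions: 4, i-PrMgCl (1.0 equiv), THF, −30 °C; then 5 (from 3, Mg, THF; 1.3 equiv), Li2CuCl4 (3 mol%), −30 → 0 °C; aq NH4Cl
Reagents that add atoms: none
Why: Kochi/Schlosser–Fouquet Cu-catalysed sp3–sp3 coupling of a primary Grignard with a primary bromide forms C8′–C9′ while the OH is masked in the flask as its magnesium alkoxide; C11′ (from 3) and C7′ (from 4) are chiral-pool spectators.

**Step 3**
Reactants: 7; 8 methyl vinyl ketone
Product: 10 (7S,11S)-12-hydroxy-7,11-dimethyldodecan-2-one, via (E)-enone 9 (not isolated)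
Conditions: 8 (4 equiv), Grubbs II (4 mol%), CH2Cl2, 40 °C; then 10% Pd/C, H2 (1 atm), rt, same flask
Reagents that add atoms: none
Why: Olefin cross-metathesis of the prenyl-type alkene with the enone partner expels isobutene to give the E-enone, whose C=C is then hydrogenated over Pd/C in the same pot without touching ketone, alcohol or stereocentres.

**Step 4**
Reactants: 10
Product: 12 (7S,11S)-2,12-bis[(tert-butyldimethylsilyl)oxy]-7,11-dimethyldodec-1-ene, via dilithium alkoxide-enolate 11 (not isolated)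
Conditions: LiTMP (2.3 equiv), THF, −78 °C (10 added to the base); TBSOTf (2.4 equiv), −78 → −40 °C; Et3N, aq NaHCO3
Reagents that add atoms: tert-butyldimethylsilyl trifluoromethanesulfonate, CC(C)(C)[Si](C)(C)OS(=O)(=O)C(F)(F)F
Why: Kinetic deprotonation of the methyl ketone at CH3 by the hindered amide followed by O-silylation gives the less substituted enolsilane and protects the primary alcohol in the same operation; no stereocentre is involved.

**Step 5 (key step)**
Reactants: 12; 2
Product: 13 (2R,9S,13S)-14-[(tert-butyldimethylsilyl)oxy]-9,13-dimethyl-2-[(2R)-6-methylheptan-2-yl]-4-oxotetradecanal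
Conditions: 2 (3 equiv), (2R,5R)-5-benzyl-2-tert-butyl-3-methylimidazolidin-4-one·TFA (30 mol%), CAN (2.2 equiv), 2,6-di-tert-butylpyridine (2.2 equiv), H2O (2 equiv), acetone, −20 °C, 24 h; crude product taken on
Reagents that add atoms: none
Why: MacMillan organo-SOMO α-enolation: CAN oxidises the catalyst-bound enamine of 2 to a radical cation with an electrophilic α-carbon, which is trapped by the CH2 terminus of enolsilane 12 and, after a second oxidation and desilylation, gives the 1,4-dicarbonyl, the (2R,5R)-catalyst (E-radical cation turned away from t-Bu, benzyl blocking one face) setting C3″ as 2R by catalyst control over the remote β-methyl centre.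

**Step 6**
Reactants: 13
Product: 15 (4R)-2-[(4R,8S)-9-[(tert-butyldimethylsilyl)oxy]-4,8-dimethylnonyl]-4-[(2R)-6-methylheptan-2-yl]cyclopent-2-en-1-one, via aldol adduct 14 (not isolated)
Conditions: KOH (0.15 M), MeOH, 0 °C, 1–2 h; AcOH quench
Reagents that add atoms: none
Why: Intramolecular aldol condensation in which only the C1″ enolate can reach the aldehyde through a five-membered transition state, then E1cB dehydration to the conjugated enone; brief cold exposure to dilute base limits epimerisation at C3″.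

**Step 7**
Reactants: 15
Product: 16 (2S,4R)-2-[(4R,8S)-9-[(tert-butyldimethylsilyl)oxy]-4,8-dimethylnonyl]-4-[(2R)-6-methylheptan-2-yl]cyclopentan-1-one
Conditions: H2 (1 atm), 5% Pd/C, EtOAc, rt
Reagents that add atoms: none
Why: Heterogeneous hydrogenation delivers H2 to the enone face anti to the bulky allylic sec-alkyl group at C4, so the new C1″ centre is cis to it (2S,4R), and the neutral conditions do not epimerise this α-centre.

**Step 8**
Reactants: 16
Product: 18 tert-butyldimethyl{[(2S,6S)-2,6-dimethyl-9-{(1R,3S)-3-[(2R)-6-methylheptan-2-yl]cyclopentyl}nonyl]oxy}silane, via tosylhydrazone 17 (not isolated)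
Conditions: TsNHNH2 (1.2 equiv), EtOH, 50 °C; evaporate; catecholborane (2 equiv), CHCl3, 0 °C; NaOAc·3H2O, reflux
Reagents that add atoms: none
Why: Kabalka deoxygenation: hydride transfer from catecholborane to the tosylhydrazone C=N and acetate-induced loss of sulfinate and N2 replace C=O by CH2 under mild conditions that do not epimerise the adjacent C1″.

**Step 9**
Reactants: 18
Product: 19 (1R,3S)-1-[(4S,8S)-9-bromo-4,8-dimethylnonyl]-3-[(2R)-6-methylheptan-2-yl]cyclopentane
Conditions: Ph3PBr2 (1.5 equiv), CH2Cl2, 0 °C → rt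
Reagents that add atoms: triphenylphosphine dibromide, BrP(Br)(c1ccccc1)(c1ccccc1)c1ccccc1
Why: Triphenylphosphine dibromide converts a primary TBS ether directly into the bromide (Appel-type SN2 on the oxyphosphonium ion), and the reacting carbon is not stereogenic.

**Step 10**
Reactants: 19; 20 (R)-citronellyl bromide
Product: 22 (1R,3S)-1-[(4R,8S,12S)-4,8,12,16-tetramethylheptadec-15-en-1-yl]-3-[(2R)-6-methylheptan-2-yl]cyclopentane, via (R)-citronellylmagnesium bromide 21 (not isolated)
Conditions: 21 (from 20, Mg, THF; 2.5 equiv), Li2CuCl4 (5 mol%), NMP (4 equiv), THF, 0 °C → rt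
Reagents that add atoms: none
Why: Cu-catalysed Grignard–alkyl bromide coupling (Kochi, Cahiez NMP variant) forms C5′–C6′, brings in C3′ from the chiral pool, and leaves the isopropylidene as the latent carboxyl.

**Step 11**
Reactants: 22
Product: 24 (4S,8S,12R)-4,8,12-trimethyl-15-{(1R,3S)-3-[(2R)-6-methylheptan-2-yl]cyclopentyl}pentadecanoic acid, via aldehyde 23 (not isolated)
Conditions: RuCl3·xH2O (3 mol%), NaIO4 (4 equiv), CCl4/MeCN/H2O (2:2:3), rt, 2 h
Reagents that add atoms: sodium periodate, [Na+].[O-]I(=O)(=O)=O; water, O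
Why: Sharpless RuO4 oxidative cleavage of the only C=C gives acetone and the aldehyde, which is oxidised on to the acid, while the saturated hydrocarbon remainder is inert over the short reaction time.

**Step 12**
Reactants: 24; 25 menadione (2-methylnaphthalene-1,4-dione)
Product: 26 2-methyl-3-{(3S,7S,11R)-3,7,11-trimethyl-14-[(1R,3S)-3-[(2R)-6-methylheptan-2-yl]cyclopentyl]tetradecyl}naphthalene-1,4-dione
Conditions: 25 (3 equiv), AgNO3 (0.3 equiv), (NH4)2S2O8 (1.5 equiv), MeCN/H2O (3:1), 75 °C, 2 h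
Reagents that add atoms: none
Why: Jacobsen–Torssell (Kochi–Anderson) Ag(I)/peroxodisulfate oxidative decarboxylation generates the primary C1′ radical, which adds to the free C3 of menadione and is re-oxidised to the quinone, with all stereocentres remote from the reaction site.

**Compound list**
1 | (R)-citronellal | O=CC[C@H](C)CCC=C(C)C | starting material
2 | (3R)-3,7-dimethyloctanal | O=CC[C@H](C)CCCC(C)C | intermediate
3 | (S)-citronellyl bromide, (6S)-8-bromo-2,6-dimethyloct-2-ene | BrCC[C@@H](C)CCC=C(C)C | starting material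
4 | (2R)-3-bromo-2-methylpropan-1-ol | OC[C@@H](C)CBr | starting material
5 | [(3S)-3,7-dimethyloct-6-en-1-yl]magnesium bromide | Br[Mg]CC[C@@H](C)CCC=C(C)C | intermediate (not isolated)
6 | chloromagnesium (2R)-3-bromo-2-methylpropan-1-olate | Cl[Mg]OC[C@@H](C)CBr | intermediate (not isolated)
7 | (2S,6R)-2,6,10-trimethylundec-9-en-1-ol | OC[C@@H](C)CCC[C@@H](C)CCC=C(C)C | intermediate
8 | methyl vinyl ketone | C=CC(C)=O | starting material
9 | (3E,7R,11S)-12-hydroxy-7,11-dimethyldodec-3-en-2-one | OC[C@@H](C)CCC[C@@H](C)CC/C=C/C(C)=O | intermediate (not isolated)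
10 | (7S,11S)-12-hydroxy-7,11-dimethyldodecan-2-one | OC[C@@H](C)CCC[C@@H](C)CCCCC(C)=O | intermediate
11 | dilithium (7S,11S)-7,11-dimethyldodec-1-ene-2,12-diolate | [Li]OC[C@@H](C)CCC[C@@H](C)CCCCC(=C)O[Li] | intermediate (not isolated)
12 | (7S,11S)-2,12-bis[(tert-butyldimethylsilyl)oxy]-7,11-dimethyldodec-1-ene | CC(C)(C)[Si](C)(C)OC[C@@H](C)CCC[C@@H](C)CCCCC(=C)O[Si](C)(C)C(C)(C)C | intermediate
13 | (2R,9S,13S)-14-[(tert-butyldimethylsilyl)oxy]-9,13-dimethyl-2-[(2R)-6-methylheptan-2-yl]-4-oxotetradecanal | CC(C)(C)[Si](C)(C)OC[C@@H](C)CCC[C@@H](C)CCCCC(=O)C[C@H]([C@H](C)CCCC(C)C)C=O | intermediate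
14 | (4R)-2-[(4R,8S)-9-[(tert-butyldimethylsilyl)oxy]-4,8-dimethylnonyl]-3-hydroxy-4-[(2R)-6-methylheptan-2-yl]cyclopentan-1-one (C2/C3 epimers) | CC(C)(C)[Si](C)(C)OC[C@@H](C)CCC[C@@H](C)CCCC1C(O)[C@@H]([C@H](C)CCCC(C)C)CC1=O | intermediate (not isolated)
15 | (4R)-2-[(4R,8S)-9-[(tert-butyldimethylsilyl)oxy]-4,8-dimethylnonyl]-4-[(2R)-6-methylheptan-2-yl]cyclopent-2-en-1-one | CC(C)(C)[Si](C)(C)OC[C@@H](C)CCC[C@@H](C)CCCC1=C[C@@H]([C@H](C)CCCC(C)C)CC1=O | intermediate
16 | (2S,4R)-2-[(4R,8S)-9-[(tert-butyldimethylsilyl)oxy]-4,8-dimethylnonyl]-4-[(2R)-6-methylheptan-2-yl]cyclopentan-1-one | CC(C)(C)[Si](C)(C)OC[C@@H](C)CCC[C@@H](C)CCC[C@@H]1C(=O)C[C@H]([C@H](C)CCCC(C)C)C1 | intermediate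
17 | p-toluenesulfonylhydrazone of 16 | CC(C)(C)[Si](C)(C)OC[C@@H](C)CCC[C@@H](C)CCC[C@@H]1C(=NNS(=O)(=O)c2ccc(C)cc2)C[C@H]([C@H](C)CCCC(C)C)C1 | intermediate (not isolated)
18 | tert-butyldimethyl{[(2S,6S)-2,6-dimethyl-9-{(1R,3S)-3-[(2R)-6-methylheptan-2-yl]cyclopentyl}nonyl]oxy}silane | CC(C)(C)[Si](C)(C)OC[C@@H](C)CCC[C@@H](C)CCC[C@@H]1CC[C@H]([C@H](C)CCCC(C)C)C1 | intermediate
19 | (1R,3S)-1-[(4S,8S)-9-bromo-4,8-dimethylnonyl]-3-[(2R)-6-methylheptan-2-yl]cyclopentane | BrC[C@@H](C)CCC[C@@H](C)CCC[C@@H]1CC[C@H]([C@H](C)CCCC(C)C)C1 | intermediate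
20 | (R)-citronellyl bromide, (6R)-8-bromo-2,6-dimethyloct-2-ene | BrCC[C@H](C)CCC=C(C)C | starting material
21 | [(3R)-3,7-dimethyloct-6-en-1-yl]magnesium bromide | Br[Mg]CC[C@H](C)CCC=C(C)C | intermediate (not isolated)
22 | (1R,3S)-1-[(4R,8S,12S)-4,8,12,16-tetramethylheptadec-15-en-1-yl]-3-[(2R)-6-methylheptan-2-yl]cyclopentane | CC(C)=CCC[C@@H](C)CCC[C@@H](C)CCC[C@@H](C)CCC[C@@H]1CC[C@H]([C@H](C)CCCC(C)C)C1 | intermediate
23 | (4S,8S,12R)-4,8,12-trimethyl-15-{(1R,3S)-3-[(2R)-6-methylheptan-2-yl]cyclopentyl}pentadecanal | O=CCC[C@@H](C)CCC[C@@H](C)CCC[C@@H](C)CCC[C@@H]1CC[C@H]([C@H](C)CCCC(C)C)C1 | intermediate (not isolated)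
24 | (4S,8S,12R)-4,8,12-trimethyl-15-{(1R,3S)-3-[(2R)-6-methylheptan-2-yl]cyclopentyl}pentadecanoic acid | OC(=O)CC[C@@H](C)CCC[C@@H](C)CCC[C@@H](C)CCC[C@@H]1CC[C@H]([C@H](C)CCCC(C)C)C1 | intermediate
25 | menadione (2-methylnaphthalene-1,4-dione) | CC1=CC(=O)c2ccccc2C1=O | starting material
26 | 2-methyl-3-{(3S,7S,11R)-3,7,11-trimethyl-14-[(1R,3S)-3-[(2R)-6-methylheptan-2-yl]cyclopentyl]tetradecyl}naphthalene-1,4-dione | CC1=C(CC[C@@H](C)CCC[C@@H](C)CCC[C@@H](C)CCC[C@@H]2CC[C@H]([C@H](C)CCCC(C)C)C2)C(=O)c2ccccc2C1=O | target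

**Totals**
Total step count: 12. Longest linear sequence: 11 steps (steps 2–12, from 3 and 4 to 26).

**Three steps most likely to fail**

Step 5 (SOMO coupling). The valuable enolsilane is the limiting partner, the reverse of the usual stoichiometry, and the aldehyde is β-branched. The fallback sets out from 12 and 2 and returns at 13. NBS (THF, 0 °C) converts 12 into the bromomethyl ketone (7S,11S)-1-bromo-12-[(tert-butyldimethylsilyl)oxy]-7,11-dimethyldodecan-2-one F1. F1 then alkylates aldehyde 2 under photoredox/enamine catalysis (Ru(bpy)3Cl2, the imidazolidinone·HOTf antipode that gives the 2R aldehyde, 2,6-lutidine, DMF, visible light). Here the α-keto carbon arrives as a reductively generated electrophilic radical from an α-halo ketone rather than through oxidation of the enamine, and the product is 13.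

Step 6 (aldol condensation). Base can epimerise C3″, which is α to the aldehyde in 13 and γ to the carbonyl in 15. The fallback sets out from 9, isolated by stopping step 3 after the metathesis, and returns at 15. LiTMP/TBSOTf (as in step 4) gives the silyloxydiene (3E,7R,11S)-2,12-bis[(tert-butyldimethylsilyl)oxy]-7,11-dimethyldodeca-1,3-diene F2. SOMO coupling of F2 with 2 under the step-5 conditions gives the enone aldehyde (2R,5E,9R,13S)-14-[(tert-butyldimethylsilyl)oxy]-9,13-dimethyl-2-[(2R)-6-methylheptan-2-yl]-4-oxotetradec-5-enal F3. Krische hydrogen-mediated reductive aldol cyclisation of F3 (Rh(cod)2OTf, (p-CF3C6H4)3P, KOAc cat., H2 1 atm, DCE, rt) generates the C1″ enolate regiospecifically by conjugate reduction and closes the ring to aldol 14 without hydroxide or alkoxide base. Catalytic TsOH in CH2Cl2 then dehydrates 14 to 15.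

Step 12 (radical alkylation of menadione). The waxy C31 acid is poorly soluble in aqueous MeCN and primary radicals give only moderate yields. The fallback sets out from 24 and returns at 26 by a polar C–C bond formation. Suárez iododecarboxylation (PhI(OAc)2, I2, hν, cyclohexane, reflux) gives (1R,3S)-1-[(4R,8S,12S)-14-iodo-4,8,12-trimethyltetradecyl]-3-[(2R)-6-methylheptan-2-yl]cyclopentane F4. Bromination of commercial 1,4-dimethoxy-2-methylnaphthalene (Br2, CH2Cl2, 0 °C) gives 2-bromo-1,4-dimethoxy-3-methylnaphthalene F5, and n-BuLi (THF, −78 °C) turns it into (1,4-dimethoxy-3-methylnaphthalen-2-yl)lithium F6. Alkylation of F6 with F4 (THF/HMPA, −78 °C → rt) gives 1,4-dimethoxy-2-methyl-3-{(3S,7S,11R)-3,7,11-trimethyl-14-[(1R,3S)-3-[(2R)-6-methylheptan-2-yl]cyclopentyl]tetradecyl}naphthalene F7. CAN (MeCN/H2O, 0 °C) oxidises F7 to quinone 26.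

**Further compounds**
F1 | step 5 | (7S,11S)-1-bromo-12-[(tert-butyldimethylsilyl)oxy]-7,11-dimethyldodecan-2-one | CC(C)(C)[Si](C)(C)OC[C@@H](C)CCC[C@@H](C)CCCCC(=O)CBr
F2 | step 6 | (3E,7R,11S)-2,12-bis[(tert-butyldimethylsilyl)oxy]-7,11-dimethyldodeca-1,3-diene | CC(C)(C)[Si](C)(C)OC[C@@H](C)CCC[C@@H](C)CC/C=C/C(=C)O[Si](C)(C)C(C)(C)C
F3 | step 6 | (2R,5E,9R,13S)-14-[(tert-butyldimethylsilyl)oxy]-9,13-dimethyl-2-[(2R)-6-methylheptan-2-yl]-4-oxotetradec-5-enal | CC(C)(C)[Si](C)(C)OC[C@@H](C)CCC[C@@H](C)CC/C=C/C(=O)C[C@H]([C@H](C)CCCC(C)C)C=O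
F4 | step 12 | (1R,3S)-1-[(4R,8S,12S)-14-iodo-4,8,12-trimethyltetradecyl]-3-[(2R)-6-methylheptan-2-yl]cyclopentane | ICC[C@@H](C)CCC[C@@H](C)CCC[C@@H](C)CCC[C@@H]1CC[C@H]([C@H](C)CCCC(C)C)C1
F5 | step 12 | 2-bromo-1,4-dimethoxy-3-methylnaphthalene | COc1c(C)c(Br)c(OC)c2ccccc12
F6 | step 12 | (1,4-dimethoxy-3-methylnaphthalen-2-yl)lithium | COc1c(C)c([Li])c(OC)c2ccccc12
F7 | step 12 | 1,4-dimethoxy-2-methyl-3-{(3S,7S,11R)-3,7,11-trimethyl-14-[(1R,3S)-3-[(2R)-6-methylheptan-2-yl]cyclopentyl]tetradecyl}naphthalene | COc1c(C)c(CC[C@@H](C)CCC[C@@H](C)CCC[C@@H](C)CCC[C@@H]2CC[C@H]([C@H](C)CCCC(C)C)C2)c(OC)c2ccccc12
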